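**Plan**
1. Numbering: ring A is C1(OH), C2(H), C3(Br), C4(OH), C5(Br), C6(OAr). Ring B is C1'(O), C2'(H), C3'(Br), C4'(OH), C5'(Br), C6'(Br).
2. Cuts, last-formed bonds first: the two O–CH3 bonds on ring A, C3'–Br and C5'–Br, the O–benzyl bond at C4', and C3–Br. Then C6–O and C5–Br are cut together.
3. Feature used: on ring A the ether oxygen (C6) and a bromine (C5) sit side by side between the para oxygens at C1 and C4. C5/C6 therefore map onto the triple bond of mirror-symmetric 3,6-dimethoxybenzyne, and O and Br can be added across it with no regiochemical choice.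
4. Forward: no ring is built. Ring A (as an o-silylaryl triflate, three steps) and ring B (as the 2-bromophenol that already holds C6'–Br, one step) are joined in step 5. C3–Br, debenzylation, C3'/C5'–Br and demethylation follow.
5. Stereochemistry: none to set, because the target has no stereocentre.

Key step: step 5

Assumption: the diaryl ether is taken to rotate freely about its C–O bonds, so the target is treated as achiral; 2,5-dimethoxyphenol and 4-(benzyloxy)phenol are taken as purchasable.

**Step 1**
Reactants: 1 2,5-dimethoxyphenol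
Product: 2 2,5-dimethoxyphenyl N-isopropylcarbamate
Conditions: i-PrNCO, Et3N (cat.), CH2Cl2, rt
Reagents that add atoms: isopropyl isocyanate, CC(C)N=C=O
Why: Amine-catalysed addition of a phenol to an isocyanate (carbamoylation) installs a secondary O-aryl carbamate that directs metalation and can later be removed under mild base.

**Step 2**
Reactants: 2 2,5-dimethoxyphenyl N-isopropylcarbamate
Product: 6 3,6-dimethoxy-2-(trimethylsilyl)phenyl N-isopropylcarbamate, via N-silyl carbamate 3 (not isolated), via aryllithium 4 (not isolated), via bis-silyl carbamate 5 (not isolated)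
Conditions: TBSOTf, TMEDA, Et2O, 0 °C → rt; n-BuLi, TMEDA, −78 °C; TMSCl, −78 °C → rt; aq NaHSO4
Reagents that add atoms: chlorotrimethylsilane, C[Si](C)(C)Cl; tert-butyldimethylsilyl triflate, CC(C)(C)[Si](C)(C)OS(=O)(=O)C(F)(F)F (silyl group in 3–5 only); n-butyllithium, [Li]CCCC (lithium in 4 only)
Why: Directed ortho-metalation, in which transient N-silylation masks the N–H, n-BuLi/TMEDA removes the one ring proton lying between two directing oxygens (carbamate and methoxy), TMSCl traps the aryllithium and the acidic work-up strips the N-silyl group.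

**Step 3**
Reactants: 6 3,6-dimethoxy-2-(trimethylsilyl)phenyl N-isopropylcarbamate
Product: 8 3,6-dimethoxy-2-(trimethylsilyl)phenyl trifluoromethanesulfonate, via silylphenol 7 (not isolated)
Conditions: DBU, Et2NH, MeCN, 40 °C; then PhNTf2, rt
Reagents that add atoms: N-phenylbis(trifluoromethanesulfonimide), O=S(=O)(N(c1ccccc1)S(=O)(=O)C(F)(F)F)C(F)(F)F
Why: E1cB cleavage of the secondary carbamate releases isopropyl isocyanate, which Et2NH scavenges, and the freed phenoxide is O-sulfonylated in the same flask, which is the established one-pot entry to o-silylaryl triflates.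

**Step 4**
Reactants: 9 4-(benzyloxy)phenol
Product: 10 4-(benzyloxy)-2-bromophenol
Conditions: Br2 (1.0 equiv), CH2Cl2, 0 °C
Reagents that add atoms: bromine, BrBr
Why: In this electrophilic aromatic bromination the free hydroxyl outranks the benzyloxy group as director and its para position is blocked, so one equivalent of bromine should enter ortho to OH and place the future C6'–Br.

**Step 5**
Reactants: 8 3,6-dimethoxy-2-(trimethylsilyl)phenyl trifluoromethanesulfonate; 10 4-(benzyloxy)-2-bromophenol
Product: 14 2-bromo-3-[4-(benzyloxy)-2-bromophenoxy]-1,4-dimethoxybenzene, via potassium phenoxide 11 (not isolated), via 3,6-dimethoxybenzyne 12 (not isolated), via arylpotassium 13 (not isolated)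
Conditions: 10 (1.5 equiv), KH, THF, 0 °C → rt; then C6F5Br (5 equiv), KF, 18-crown-6, slow addition of 8, THF, 0 °C → rt; H2O
Reagents that add atoms: bromopentafluorobenzene, Fc1c(F)c(F)c(Br)c(F)c1F; potassium hydride, [K+].[H-] (potassium in 11 and 13 only)
Why: Proposed new method: KF/18-crown-6 desilylates 8 with loss of triflate (1,2-elimination) to aryne 12, phenoxide 11 adds through oxygen to one end of the C5≡C6 bond (C6–O), and the in-plane carbanion 13 left at C5, which the neighbouring C4 methoxy group stabilises by induction, attacks the bromine of C6F5Br halophilically (C5–Br) and expels the stabilised C6F5 anion. The closest known reaction types are the O-arylation of phenols by o-silylaryl triflates and the three-component aryne couplings in which a sulfur or nitrogen nucleophile adds and the aryl anion is halogenated by a polyhalogenated donor such as C6F5Br, so the untested part is the pairing of a phenoxide with a bromine donor. No ring is closed and no stereocentre is formed, so neither a mode of closure nor a controlling element is at issue. Site selectivity is not required, because 12 has a mirror plane that exchanges C5 and C6 and both modes of addition give 14. The selectivity that is required is bromine transfer ahead of protonation of 13, and it is served by KH (only H2 is left behind), by THF in place of the C–H acidic MeCN, by slow addition of 8 and by a fivefold excess of donor. Substrate and donor help further: 13 has no leaving group ortho to the carbanion (no second aryne), the single ring B bromine cannot be reached from C5 in a linear C···Br–C geometry, an oxygen nucleophile cannot displace the C6F5 anion from bromine so 11 is not brominated, and BrCF2CF2Br is avoided because phenoxides consume it in a chain through tetrafluoroethylene.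

**Step 6**
Reactants: 14 2-bromo-3-[4-(benzyloxy)-2-bromophenoxy]-1,4-dimethoxybenzene
Product: 15 2-[4-(benzyloxy)-2-bromophenoxy]-3,5-dibromo-1,4-dimethoxybenzene
Conditions: NBS (1.05 equiv), MeCN, 0 °C → rt, dark
Reagents that add atoms: N-bromosuccinimide, O=C1CCC(=O)N1Br
Why: In this electrophilic aromatic bromination attack at C3 gives a σ-complex whose charge rests on the carbons bearing the C4 methoxy and C6 aryloxy oxygens, whereas attack at C2 is helped only by the C1 methoxy oxygen and the C5 bromine, and the step is placed before ring B is loaded with bromine so that the aryloxy oxygen is as good a donor as possible, while stray attack at C3' would only anticipate step 8.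

**Step 7**
Reactants: 15 2-[4-(benzyloxy)-2-bromophenoxy]-3,5-dibromo-1,4-dimethoxybenzene
Product: 17 3-bromo-4-(2,4-dibromo-3,6-dimethoxyphenoxy)phenol, via aryloxydichloroborane 16 (not isolated)
Conditions: BCl3, C6HMe5, CH2Cl2, −78 °C; then H2O
Reagents that add atoms: boron trichloride, ClB(Cl)Cl (boron and chlorine in 16 only; none stays in 17)
Why: In this Lewis acid debenzylation with a cation scavenger BCl3 ionises the benzylic C–O bond at −78 °C, pentamethylbenzene takes up the benzyl cation by Friedel–Crafts alkylation before it can attack either electron-rich ring, and the aryl methyl ethers, the diaryl ether and the C–Br bonds (which rule out hydrogenolysis) should be left alone at this temperature.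

**Step 8**
Reactants: 17 3-bromo-4-(2,4-dibromo-3,6-dimethoxyphenoxy)phenol
Product: 19 2,3,6-tribromo-4-(2,4-dibromo-3,6-dimethoxyphenoxy)phenol, via dibromophenol 18 (not isolated)
Conditions: Br2 (2.1 equiv), AcOH–CH2Cl2, 0 °C → rt
Reagents that add atoms: bromine, BrBr
Why: In this ortho-bromination of a para-blocked phenol the freed C4'–OH activates C3' and then C5' far above the two remaining C–H positions, since C2' is meta to the hydroxyl and C2 sits on a ring that already carries two bromines.

**Step 9**
Reactants: 19 2,3,6-tribromo-4-(2,4-dibromo-3,6-dimethoxyphenoxy)phenol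
Product: 21 3,5-dibromo-2-(2,3,5-tribromo-4-hydroxyphenoxy)benzene-1,4-diol (CNP0084224.0), via tris(dibromoboryl) ether 20 (not isolated)
Conditions: BBr3 (5 equiv), CH2Cl2, −78 °C → rt; degassed H2O, 0 °C
Reagents that add atoms: boron tribromide, BrB(Br)Br (boron and its bromine in 20 only; none stays in 21)
Why: Aryl methyl ether cleavage with BBr3 (O-complexation, then SN2 attack of bromide on methyl), the usual last step for methoxylated polybrominated diphenyl ethers, should leave the diaryl ether and all five C–Br bonds untouched, and hydrolysis of 20 with exclusion of air frees the hydroquinone.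

**Compound list**
1 | 2,5-dimethoxyphenol | COc1ccc(OC)c(O)c1 | starting material
2 | 2,5-dimethoxyphenyl N-isopropylcarbamate | COc1ccc(OC)c(OC(=O)NC(C)C)c1 | intermediate
3 | 2,5-dimethoxyphenyl N-(tert-butyldimethylsilyl)-N-isopropylcarbamate | COc1ccc(OC)c(OC(=O)N(C(C)C)[Si](C)(C)C(C)(C)C)c1 | intermediate
4 | 2-{[N-(tert-butyldimethylsilyl)-N-isopropylcarbamoyl]oxy}-3,6-dimethoxyphenyllithium | COc1ccc(OC)c(OC(=O)N(C(C)C)[Si](C)(C)C(C)(C)C)c1[Li] | intermediate
5 | 3,6-dimethoxy-2-(trimethylsilyl)phenyl N-(tert-butyldimethylsilyl)-N-isopropylcarbamate | COc1ccc(OC)c(OC(=O)N(C(C)C)[Si](C)(C)C(C)(C)C)c1[Si](C)(C)C | intermediate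
6 | 3,6-dimethoxy-2-(trimethylsilyl)phenyl N-isopropylcarbamate | COc1ccc(OC)c(OC(=O)NC(C)C)c1[Si](C)(C)C | intermediate
7 | 3,6-dimethoxy-2-(trimethylsilyl)phenol (present as its DBU salt) | COc1ccc(OC)c(O)c1[Si](C)(C)C | intermediate
8 | 3,6-dimethoxy-2-(trimethylsilyl)phenyl trifluoromethanesulfonate | COc1ccc(OC)c(OS(=O)(=O)C(F)(F)F)c1[Si](C)(C)C | intermediate
9 | 4-(benzyloxy)phenol | Oc1ccc(OCc2ccccc2)cc1 | starting material
10 | 4-(benzyloxy)-2-bromophenol | Oc1ccc(OCc2ccccc2)cc1Br | intermediate
11 | potassium 4-(benzyloxy)-2-bromophenoxide | [K+].[O-]c1ccc(OCc2ccccc2)cc1Br | intermediate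
12 | 3,6-dimethoxybenzyne (1,4-dimethoxycyclohexa-1,3-dien-5-yne) | COC1=CC=C(OC)C#C1 | intermediate
13 | 2-[4-(benzyloxy)-2-bromophenoxy]-3,6-dimethoxyphenylpotassium | COc1ccc(OC)c([K])c1Oc1ccc(OCc2ccccc2)cc1Br | intermediate
14 | 2-bromo-3-[4-(benzyloxy)-2-bromophenoxy]-1,4-dimethoxybenzene | COc1ccc(OC)c(Br)c1Oc1ccc(OCc2ccccc2)cc1Br | intermediate
15 | 2-[4-(benzyloxy)-2-bromophenoxy]-3,5-dibromo-1,4-dimethoxybenzene | COc1cc(Br)c(OC)c(Br)c1Oc1ccc(OCc2ccccc2)cc1Br | intermediate
16 | [3-bromo-4-(2,4-dibromo-3,6-dimethoxyphenoxy)phenoxy]dichloroborane | COc1cc(Br)c(OC)c(Br)c1Oc1ccc(OB(Cl)Cl)cc1Br | intermediate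
17 | 3-bromo-4-(2,4-dibromo-3,6-dimethoxyphenoxy)phenol | COc1cc(Br)c(OC)c(Br)c1Oc1ccc(O)cc1Br | intermediate
18 | 2,5-dibromo-4-(2,4-dibromo-3,6-dimethoxyphenoxy)phenol | COc1cc(Br)c(OC)c(Br)c1Oc1cc(Br)c(O)cc1Br | intermediate
19 | 2,3,6-tribromo-4-(2,4-dibromo-3,6-dimethoxyphenoxy)phenol | COc1cc(Br)c(OC)c(Br)c1Oc1cc(Br)c(O)c(Br)c1Br | intermediate
20 | 3,5-dibromo-1,4-bis(dibromoboryloxy)-2-[2,3,5-tribromo-4-(dibromoboryloxy)phenoxy]benzene | BrB(Br)Oc1cc(Br)c(OB(Br)Br)c(Br)c1Oc1cc(Br)c(OB(Br)Br)c(Br)c1Br | intermediate
21 | 3,5-dibromo-2-(2,3,5-tribromo-4-hydroxyphenoxy)benzene-1,4-diol | Oc1cc(Br)c(O)c(Br)c1Oc1cc(Br)c(O)c(Br)c1Br | target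

**Step count**
Total step count: 9.
Longest linear sequence: 8 steps (1 → 2 → 6 → 8 → 14 → 15 → 17 → 19 → 21). The ring B branch (9 → 10) joins at step 5.

**Steps most likely to fail**

**Step 5 (new method).**
- What may go wrong:
  - Protonation of arylpotassium 13 may outrun bromine transfer.
  - Phenoxide 11 may be lost by nucleophilic aromatic substitution at the para fluorine of C6F5Br.
  - The aryne may be captured by the C6F5 anion as it builds up.
- Fallback: it uses known chemistry only. The ether is made by SNAr and both ring A bromines are placed by a free phenol. It sets out from 1 and comes back at 17.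
- NBS (2 equiv, CH2Cl2, 0 °C) should brominate 1 first para to the hydroxyl, giving 4-bromo-2,5-dimethoxyphenol F1. It should then brominate ortho to it, giving 2,4-dibromo-3,6-dimethoxyphenol F2.
- F2 displaces fluoride from commercial 3-bromo-4-fluorobenzaldehyde (O=Cc1ccc(F)c(Br)c1; K2CO3, DMF, 100 °C) to give 3-bromo-4-(2,4-dibromo-3,6-dimethoxyphenoxy)benzaldehyde F3.
- Baeyer–Villiger oxidation (mCPBA, CH2Cl2) converts the formyl group into 3-bromo-4-(2,4-dibromo-3,6-dimethoxyphenoxy)phenyl formate F4. K2CO3/MeOH then releases 17.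

**Step 6.**
- What may go wrong: site selectivity between C3 and C2 may be poor. The aryloxy group is wedged between OMe and Br and may twist out of conjugation with ring A. The C5 bromine would then steer the electrophile para to itself, to C2.
- Fallback: the polarity is reversed, with bromide acting as nucleophile on the ring A quinone. It sets out from 14 and comes back at 15.
- (NH4)2Ce(NO3)6 (MeCN–H2O, 0 °C) should oxidatively demethylate the more electron-rich ring A to 2-[4-(benzyloxy)-2-bromophenoxy]-3-bromo-1,4-benzoquinone F5.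
- In this quinone the aryloxy oxygen is a vinylogous ester donor toward the C4 carbonyl, so the C1 carbonyl is the stronger acceptor. HBr (48% aq, CHCl3, 0 °C) should therefore deliver bromide to its β-carbon, C3.
- Enolisation gives 2-[4-(benzyloxy)-2-bromophenoxy]-3,5-dibromobenzene-1,4-diol F6. MeI/K2CO3 (acetone, under N2) then gives 15.

**Step 3.**
- What may go wrong: the bulky PhNTf2 may triflate only sluggishly a phenoxide flanked by OMe and SiMe3. The electron-rich arylsilane may also be protodesilylated while it waits in warm amine base.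
- Fallback: silicon is delivered from oxygen by retro-Brook rearrangement and the triflation is done cold with Tf2O. It sets out from 2 and comes back at 8.
- 2 is N-silylated and lithiated as in step 2 (3, then 4). 4 is then quenched with BrCCl2CCl2Br instead of TMSCl to give 2-bromo-3,6-dimethoxyphenyl N-(tert-butyldimethylsilyl)-N-isopropylcarbamate F7.
- The aq NaHSO4 work-up converts this into 2-bromo-3,6-dimethoxyphenyl N-isopropylcarbamate F8. DBU/Et2NH (MeCN, 40 °C) frees 2-bromo-3,6-dimethoxyphenol F9.
- HN(SiMe3)2 (THF, reflux) gives (2-bromo-3,6-dimethoxyphenoxy)trimethylsilane F10.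
- n-BuLi (THF, −78 °C) exchanges bromine for lithium to give 3,6-dimethoxy-2-(trimethylsilyloxy)phenyllithium F11. Its silyl group shifts from O to C to give lithium 3,6-dimethoxy-2-(trimethylsilyl)phenoxide F12.
- Tf2O added to the same flask gives 8.

**Further compounds**
F1 | step 5 | 4-bromo-2,5-dimethoxyphenol | COc1cc(Br)c(OC)cc1O
F2 | step 5 | 2,4-dibromo-3,6-dimethoxyphenol | COc1cc(Br)c(OC)c(Br)c1O
F3 | step 5 | 3-bromo-4-(2,4-dibromo-3,6-dimethoxyphenoxy)benzaldehyde | COc1cc(Br)c(OC)c(Br)c1Oc1ccc(C=O)cc1Br
F4 | step 5 | 3-bromo-4-(2,4-dibromo-3,6-dimethoxyphenoxy)phenyl formate | COc1cc(Br)c(OC)c(Br)c1Oc1ccc(OC=O)cc1Br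
F5 | step 6 | 2-[4-(benzyloxy)-2-bromophenoxy]-3-bromo-1,4-benzoquinone | O=C1C=CC(=O)C(Br)=C1Oc1ccc(OCc2ccccc2)cc1Br
F6 | step 6 | 2-[4-(benzyloxy)-2-bromophenoxy]-3,5-dibromobenzene-1,4-diol | Oc1cc(Br)c(O)c(Br)c1Oc1ccc(OCc2ccccc2)cc1Br
F7 | step 3 | 2-bromo-3,6-dimethoxyphenyl N-(tert-butyldimethylsilyl)-N-isopropylcarbamate | COc1ccc(OC)c(OC(=O)N(C(C)C)[Si](C)(C)C(C)(C)C)c1Br
F8 | step 3 | 2-bromo-3,6-dimethoxyphenyl N-isopropylcarbamate | COc1ccc(OC)c(OC(=O)NC(C)C)c1Br
F9 | step 3 | 2-bromo-3,6-dimethoxyphenol | COc1ccc(OC)c(O)c1Br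
F10 | step 3 | (2-bromo-3,6-dimethoxyphenoxy)trimethylsilane | COc1ccc(OC)c(O[Si](C)(C)C)c1Br
F11 | step 3 | 3,6-dimethoxy-2-(trimethylsilyloxy)phenyllithium | COc1ccc(OC)c(O[Si](C)(C)C)c1[Li]
F12 | step 3 | lithium 3,6-dimethoxy-2-(trimethylsilyl)phenoxide | [Li+].[O-]c1c(OC)ccc(OC)c1[Si](C)(C)C
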